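## Structural features

The target is a 21-membered cyclophane built from two benzene rings and one unbranched (CH2)14 chain. Ring A is a 1,3,5-trisubstituted, resorcinol-type ring that carries a free hydroxyl, the diaryl ether oxygen and one end of the chain. Ring B is a hydroquinone (OH at C1 and C4) with the ether oxygen at C2 and the other chain end at C6, so both links to ring A flank the C1 hydroxyl. The large ring runs through three atoms of each arene, the ether oxygen and fourteen methylene groups (3 + 3 + 1 + 14 = 21). There is no stereocentre and no stereogenic double bond, so no configuration has to be set. The fragile parts are the hydroquinone, which air oxidizes to the quinone, and the electron-rich ring A, which is open to oxidants and electrophiles. The real difficulties are the entropically costly closure of a large floppy ring and the making of a diaryl ether at an electron-rich ring B carbon next to an oxygenated carbon, where ordinary SNAr chemistry is not available; in addition, three phenolic oxygens must be told apart. The key step uses the position of the ether carbon C2 of ring B, ortho to C1–OH and meta to C4–OH: once ring B is a 1,4-benzoquinone, C2 is the beta carbon of the O=C4–C3=C2 enone and, with bromine on it, a vinylogous acyl bromide that a ring A phenoxide can substitute.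

## Logic of the disconnections

15 to 13. The final operation is to be a single neutral hydrogenation. 15 is therefore traced back to 13 by raising ring B to the quinone level and capping the ring A hydroxyl as a benzyl ether; the only bond cut is O–CH2Ph, and 14 lies on the way. The gain is that the air-sensitive triol appears only in the last flask and no Lewis-acid dealkylation is needed on it. The demand is that hydrogen over palladium reduce the quinone and cleave the benzyl ether without touching the diaryl ether.

13 to 12 and 11. The C2–O bond between ring B and the ring A oxygen is cut. This opens the 21-membered ring and gives an open chain with a phenoxide at one end and a C–Br carbon of a quinone at the other (12). The cut is made here because the quinone level turns this carbon into an electrophile without any metal. 12 is stored as the silyl ether 11 (O–Si bond), so that the nucleophile exists only in the dilute cyclization flask. The forward step must favour ring closure over chain growth, attack at the bromo carbon over the two C–H enone carbons, and O-attack over C-attack.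

11 to 10. The two carbonyl groups are traced back to two aryl methyl ethers, so that ring B travels through the organometallic steps as an inert arene. The gain is a bromoarene that survives borane and palladium chemistry. The demand is an oxidant that converts the para-dimethoxy ring B and leaves the meta-dioxygenated ring A, its silyl ether and its benzyl ether alone.

10 to 9 and 5, and 9 to 8. The bond between ring B C6 and the first chain CH2 is cut, which gives a primary alkylborane (9, from the terminal alkene 8) and the symmetric dibromide 5. The gain is that ring B comes from a cheap, symmetric building block whose second bromine is exactly the leaving group needed later. The demand is coupling at only one of two equivalent C–Br bonds.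

8 to 7 and 3, and 7 to 6. The bond between ring A and the other end of the chain is cut in the same way. This gives the alkylborane 7, from one end of the symmetric diene 6, and the aryl bromide 3. The whole C14 tether is thus bought in one piece. The demand is hydroboration of one alkene only, met by an excess of 6.

5 to 4, and 3 to 2 to 1. Only bonds to protecting groups are cut here (O–CH3, O–Si, O–CH2Ph). Because 1 is symmetric, its single mono-benzylation decides which ring A oxygen becomes the ether and which the free phenol. The demand is control of mono- against bis-alkylation, met by an excess of 1.

## Other disconnections considered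

Alternative 1: Ring A is taken apart, so the ether oxygen travels on ring B as the ynol ether A3 and the remaining four ring A carbons with the chain come from the cyclobutenone A2.
- Forward step: on heating, A2 opens to a vinylketene that adds [2+2] to the triple bond of A3. The new cyclobutenone opens again, the dienylketene closes by a six-electron electrocyclization and tautomerizes to the phenol A1, with the aryloxy group and the chain both meta to the new hydroxyl.
- In favour: no aryl C–O coupling is needed at all, the 1,3,5 pattern follows from the mechanism, and the ring A phenol is born free.
- Better than the chosen plan: the later macrocyclization would be a ring-closing metathesis of two terminal alkenes, a better-documented closure for a ring of this size than a phenoxide–quinone etherification. No strong oxidant has to act next to an electron-rich ring.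
- Against: A3 belongs to a sensitive class, needs several steps, and is a weaker ketenophile than the alkyl or silyl ynol ethers normally used. A2 is itself a multi-step compound. After A1 come metathesis, alkene hydrogenation and two O-demethylations.
- Comparison: both plans treat the ether as the hard bond; this one hides it in a building block, the chosen one makes it last. In regiocontrol the pericyclic cascade is at least the equal of the addition–elimination. In step count (probably twelve or more against eight) and in the simplicity of the starting materials the chosen plan is ahead.

Alternative 2: Ring B is taken apart into the alkyne, the carbene carbon with its alkenyl group, and one CO, all held in the open-chain pentacarbonylchromium carbene A5.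
- Forward step: in dilute solution A5 loses CO, the tethered aryloxyalkyne inserts with its oxygen-bearing carbon next to the CO-derived carbon, and CO insertion and electrocyclization follow. Ring B, as a 4-methoxyphenol, and the 21-membered ring appear together in A4 once chromium is released.
- Better than the chosen plan: three C–C bonds and two rings form in one step. The 1-hydroxy-2-aryloxy-4-methoxy-6-alkyl pattern is fixed by the mechanism, and ring B needs no redox adjustment before or after.
- Equal to the chosen plan: both close the macrocycle in the step that completes ring B's substitution, and both need high dilution.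
- Against: A5 combines an ynol ether and a Fischer carbene on a C14 tether and would be long and delicate to assemble. Chromium is used in stoichiometric amount. Heteroatom-substituted alkynes can divert alkenylcarbene complexes to products without CO insertion. The electronic bias of an ynol ether may oppose the steric regiochemistry that the tether requires.
- Comparison: after A4 two O-demethylations remain, against one hydrogenation in the chosen plan. The overall count should be eleven steps or more.

Alternative 3: The bond from ring B C6 to the benzylic CH2 is cut and traced back to a [3,3] shift. The chain then hangs from the ring B phenol oxygen through its secondary allylic carbon in the 19-membered ether A7.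
- Forward step: heating A7 moves the allyl unit from oxygen to the only unsubstituted ortho carbon through a six-membered transition state. The terminal vinyl carbon becomes the benzylic CH2, and enolization gives the phenol A6, two ring atoms larger, with an (E)-alkene.
- Better than the chosen plan: the key step is unimolecular and reagent-free, needs no dilution, and has no ambident-nucleophile problem. The ortho position is unambiguous, the alkene geometry is irrelevant because the alkene is hydrogenated later, and the diaryl ether can be made intermolecularly before any large ring exists.
- Against: a macrocyclization is not avoided, only moved to the making of A7. There a secondary allylic aryl ether must be closed to a 19-membered ring in competition with allylic transposition and elimination. Such ethers also ionize on heating, and the chair transition state must be reached inside the macrocycle. The intermolecular diaryl ether still needs a copper coupling at an electron-rich, ortho-oxygenated carbon, which is the bond the chosen plan makes easy.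
- Comparison: after A6 come hydrogenation and two O-demethylations. The count should be eleven to thirteen steps against eight.

Key step: step 7

Remark on the chemistry: the target has no stereogenic element. Ring A's reacting oxygen is carried as a triisopropylsilyl ether and its other oxygen as a benzyl ether; this changes protecting groups only and leaves the bond formed in the key step and both of its skeletons unchanged.

## Route

Step 1
Reactants: 1 5-bromobenzene-1,3-diol
Product: 2 3-(benzyloxy)-5-bromophenol
Conditions: 1 (2.5 equiv), BnBr (1.0 equiv), K2CO3 (1.0 equiv), acetone, reflux
Reagents that add atoms: benzyl bromide, BrCc1ccccc1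
Why: Williamson ether synthesis on a symmetric diol; the excess of 1 should keep bis-benzylation low, and unreacted 1 is recovered by chromatography and reused.

Step 2
Reactants: 2 3-(benzyloxy)-5-bromophenol
Product: 3 [3-(benzyloxy)-5-bromophenoxy]tri(propan-2-yl)silane
Conditions: TIPSCl (1.2 equiv), imidazole (2.5 equiv), DMF, rt
Reagents that add atoms: chlorotri(propan-2-yl)silane, CC(C)[Si](Cl)(C(C)C)C(C)C
Why: O-silylation of a phenol; the triisopropylsilyl ether is chosen because it should survive the aqueous phosphate of the couplings and the acidic oxidation, yet is cleaved by fluoride.

Step 3
Reactants: 4 2,6-dibromo-4-methoxyphenol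
Product: 5 1,3-dibromo-2,5-dimethoxybenzene
Conditions: MeI (1.5 equiv), K2CO3 (2 equiv), DMF, rt
Reagents that add atoms: iodomethane, CI
Why: Williamson O-methylation of an acidic, hindered phenol; the product is symmetric, so either bromine can be coupled later.

Step 4
Reactants: 6 tetradeca-1,13-diene; 3 [3-(benzyloxy)-5-bromophenoxy]tri(propan-2-yl)silane
Product: 8 [3-(benzyloxy)-5-(tetradec-13-en-1-yl)phenoxy]tri(propan-2-yl)silane, via B-tetradecenyl-9-BBN 7 (not isolated)
Conditions: 6 (5 equiv), 9-BBN (1.3 equiv), THF, 0 °C to rt; then 3 (1.0 equiv), PdCl2(dppf) (3 mol%), 3 M aq K3PO4 (3 equiv), THF, 60 °C
Reagents that add atoms: 9-borabicyclo[3.3.1]nonane, B1C2CCCC1CCC2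
Why: anti-Markovnikov hydroboration of one terminal alkene of 6 (statistical control through its excess) places the borabicyclononyl unit in 7 only, and the B-alkyl Suzuki–Miyaura coupling with the aryl bromide releases it again as the borinic acid, so 8 holds none of its atoms; the bidentate phosphine favours reductive elimination over beta-hydride loss, and the silyl and benzyl ethers should be inert.

Step 5
Reactants: 8 [3-(benzyloxy)-5-(tetradec-13-en-1-yl)phenoxy]tri(propan-2-yl)silane; 5 1,3-dibromo-2,5-dimethoxybenzene
Product: 10 {3-(benzyloxy)-5-[14-(3-bromo-2,5-dimethoxyphenyl)tetradecyl]phenoxy}tri(propan-2-yl)silane, via B-alkyl-9-BBN 9 (not isolated)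
Conditions: 9-BBN (1.2 equiv), THF, rt; then 5 (3.5 equiv), PdCl2(dppf) (5 mol%), 3 M aq K3PO4 (3 equiv), THF, 60 °C
Reagents that add atoms: 9-borabicyclo[3.3.1]nonane, B1C2CCCC1CCC2
Why: second hydroboration and B-alkyl Suzuki–Miyaura coupling, in which the boron unit sits in 9 only and is lost again on coupling; mono-coupling should be favoured by the excess of 5 (recovered) and because the C–Br bond left in 10 sits on a more electron-rich ring than those of 5 and should add to zerovalent palladium more slowly.

Step 6
Reactants: 10 {3-(benzyloxy)-5-[14-(3-bromo-2,5-dimethoxyphenyl)tetradecyl]phenoxy}tri(propan-2-yl)silane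
Product: 11 2-bromo-6-{14-[3-(benzyloxy)-5-(triisopropylsilyloxy)phenyl]tetradecyl}cyclohexa-2,5-diene-1,4-dione
Conditions: Ce(NH4)2(NO3)6 (2.3 equiv), MeCN–CH2Cl2–H2O, 0 °C, 20 min
Reagents that add atoms: water, O
Why: oxidative demethylation of a para-dimethoxyarene by tetravalent cerium; the radical cation of ring B is trapped by water at the ether carbons and methanol is lost twice, while the meta-dioxygenated ring A is harder to oxidize and has no quinone outlet, and the silyl and benzyl ethers should survive the short, cold, acidic exposure.

Step 7
Reactants: 11 2-bromo-6-{14-[3-(benzyloxy)-5-(triisopropylsilyloxy)phenyl]tetradecyl}cyclohexa-2,5-diene-1,4-dione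
Product: 13 macrocyclic 2-aryloxy-6-alkyl-1,4-benzoquinone benzyl ether (21-membered ring: quinone C2–O–ring A and quinone C6–(CH2)14–ring A), via cesium phenoxide 12 (not isolated)
Conditions: CsF (8 equiv), amine-free DMF, rt, Ar, 11 added by syringe pump over 12 h (final 1 mM); AcOH quench
Reagents that add atoms: cesium fluoride, [Cs+].[F-]
Why: Fluoride cleaves the aryl O–Si bond of 11 and releases the phenoxide 12, which carries cesium only as its counter-ion until bromide leaves, in the dilute flask; its oxygen adds to C2 of the quinone, the bromine-bearing beta carbon of the O=C4–C3=C2 enone, and the enolate expels bromide to restore the quinone, so the diaryl ether bond and the large ring form in one addition–elimination. The closest known reaction type is the intermolecular substitution of halo-1,4-benzoquinones by phenoxides to aryloxyquinones, run here intramolecularly under the high-dilution practice of SNAr macro-etherifications. The ring closes in a 21-exo-trig mode, since the attacked C2=C3 bond lies outside the new ring, and the (CH2)14 tether is long enough to reach C2 without strain. No stereocentre is formed. Three selectivities are needed: ring closure over oligomerization, attack at C2 over C3 and C5, and O-attack over C-attack of the ambident phenoxide. Slow addition into a large volume should secure the first, because the phenoxide never accumulates. The second rests on the leaving group: only the adduct at C2 can lose bromide, and adducts at the C–H carbons can only revert. The third rests on the cesium counter-ion in a dipolar aprotic solvent, which leaves the oxygen terminus free, and on the benzyl cap, which prevents a far more C-nucleophilic resorcinol dianion; the acid quench protects the vinylogous ester product from hydroxide and fluoride.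

Step 8
Reactants: 13 macrocyclic 2-aryloxy-6-alkyl-1,4-benzoquinone benzyl ether
Product: 15 target cyclophane triol (ring B hydroquinone and ring A free phenol), via hydroquinone benzyl ether 14 (not isolated)
Conditions: H2 (1 atm), 10% Pd/C, EtOAc–EtOH, rt; filtration under Ar
Reagents that add atoms: none
Why: catalytic hydrogenation reduces the quinone to the hydroquinone at once and then hydrogenolyses the aryl benzyl ether; the diaryl ether and the alkyl chain are inert, and filtration under argon should keep the hydroquinone from re-oxidizing.

## Compound list

1 | 5-bromobenzene-1,3-diol | Oc1cc(O)cc(Br)c1 | starting material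
2 | 3-(benzyloxy)-5-bromophenol | Oc1cc(Br)cc(OCc2ccccc2)c1 | intermediate
3 | [3-(benzyloxy)-5-bromophenoxy]tri(propan-2-yl)silane | CC(C)[Si](Oc1cc(Br)cc(OCc2ccccc2)c1)(C(C)C)C(C)C | intermediate
4 | 2,6-dibromo-4-methoxyphenol | COc1cc(Br)c(O)c(Br)c1 | starting material
5 | 1,3-dibromo-2,5-dimethoxybenzene | COc1cc(Br)c(OC)c(Br)c1 | intermediate
6 | tetradeca-1,13-diene | C=CCCCCCCCCCCC=C | starting material
7 | 9-(tetradec-13-en-1-yl)-9-borabicyclo[3.3.1]nonane | C=CCCCCCCCCCCCCB1C2CCCC1CCC2 | intermediate
8 | [3-(benzyloxy)-5-(tetradec-13-en-1-yl)phenoxy]tri(propan-2-yl)silane | C=CCCCCCCCCCCCCc1cc(OCc2ccccc2)cc(O[Si](C(C)C)(C(C)C)C(C)C)c1 | intermediate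
9 | 9-{14-[3-(benzyloxy)-5-(triisopropylsilyloxy)phenyl]tetradecyl}-9-borabicyclo[3.3.1]nonane | CC(C)[Si](Oc1cc(CCCCCCCCCCCCCCB2C3CCCC2CCC3)cc(OCc2ccccc2)c1)(C(C)C)C(C)C | intermediate
10 | {3-(benzyloxy)-5-[14-(3-bromo-2,5-dimethoxyphenyl)tetradecyl]phenoxy}tri(propan-2-yl)silane | COc1cc(Br)c(OC)c(CCCCCCCCCCCCCCc2cc(OCc3ccccc3)cc(O[Si](C(C)C)(C(C)C)C(C)C)c2)c1 | intermediate
11 | 2-bromo-6-{14-[3-(benzyloxy)-5-(triisopropylsilyloxy)phenyl]tetradecyl}cyclohexa-2,5-diene-1,4-dione | O=C1C=C(Br)C(=O)C(CCCCCCCCCCCCCCc2cc(OCc3ccccc3)cc(O[Si](C(C)C)(C(C)C)C(C)C)c2)=C1 | intermediate
12 | cesium 3-(benzyloxy)-5-[14-(5-bromo-3,6-dioxocyclohexa-1,4-dien-1-yl)tetradecyl]phenolate | [Cs+].[O-]c1cc(OCc2ccccc2)cc(CCCCCCCCCCCCCCC2=CC(=O)C=C(Br)C2=O)c1 | intermediate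
13 | 21-membered macrocyclic 2-aryloxy-6-alkyl-1,4-benzoquinone: quinone C2–O–C1 of a 5-(benzyloxy)-1,3-phenylene ring A, quinone C6–(CH2)14–C3 of ring A | O=C1C=C2Oc3cc(OCc4ccccc4)cc(c3)CCCCCCCCCCCCCCC(=C1)C2=O | intermediate
14 | hydroquinone of 13 (ring B 1,4-diol, ring A benzyl ether intact) | c1ccccc1COc1cc2cc(c1)Oc1cc(O)cc(c1O)CCCCCCCCCCCCCC2 | intermediate
15 | target: 21-membered cyclophane with ring A phenol, ring B hydroquinone, diaryl ether and (CH2)14 bridge | Oc1cc2cc(c1)Oc1cc(O)cc(c1O)CCCCCCCCCCCCCC2 | target

## Step count and least certain steps

Total step count: 8. Longest linear sequence: 7 (steps 1, 2, 4, 5, 6, 7, 8); step 3 is a one-step branch.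

Step 7 (key step). The most likely failures are chain growth in place of ring closure, carbon attack by the electron-rich phenoxide ring on the quinone, and base-induced decay of the quinone (hydroxide from wet fluoride, amine from the solvent, redox side reactions). All of these arise because a strong nucleophile and a strong electrophile share one molecule and the ring is large. Desilylation that is slow relative to addition would raise the stationary concentration of electrophile and favour dimers.

Fallback: ring closure at the arene level by copper catalysis, which is known chemistry for diaryl ether cyclophanes. It sets out from 10. Tetrabutylammonium fluoride in THF removes the silyl group and gives 3-(benzyloxy)-5-[14-(3-bromo-2,5-dimethoxyphenyl)tetradecyl]phenol F1. An intramolecular Ullmann coupling (CuI, N,N-dimethylglycine, Cs2CO3, dioxane, 100 °C, high dilution) should give the macrocyclic diaryl ether with ring B as its dimethyl ether and ring A as its benzyl ether F2. BBr3 in CH2Cl2 (−78 °C to rt) should then cleave both methyl ethers and the benzyl ether, and the route is rejoined at 15.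

Step 6. The most likely failure is over-oxidation: attack of tetravalent cerium on ring A (oxidative coupling, nitration, or debenzylation through its radical cation). The meta-dioxygenated, alkylated ring A is only moderately harder to oxidize than the brominated ring B, whose hindered C2 methoxy group is twisted out of conjugation. Partial loss of the silyl group in the acidic medium would make this worse, since a free phenol oxidizes faster.

Fallback: ring B is changed so that it can be oxidized by a reagent that needs a free phenol. It sets out from 4 and 8. 4 is protected with chloromethyl methyl ether and i-Pr2NEt as 1,3-dibromo-5-methoxy-2-(methoxymethoxy)benzene F3. Borane 9, made from 8 as in step 5, is coupled with an excess of F3 to the mono-coupled bromoarene methoxymethyl ether F4. Catalytic HCl in MeOH–THF removes the acetal and gives the 2-bromo-6-alkyl-4-methoxyphenol F5. PhI(OAc)2 in aqueous MeCN at 0 °C, a known oxidative demethylation of para-methoxyphenols, should give the bromoquinone, and the route is rejoined at 11.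

Step 5. The most likely failures are double coupling at both equivalent C–Br bonds and reduction of the borane partner through beta-hydride elimination or protodeboronation. Selectivity rests only on stoichiometry and a modest electronic difference.

Fallback: the two halogens are made different. It sets out from 5. One bromine–lithium exchange (n-BuLi, 1.0 equiv, THF, −78 °C) followed by I2 gives 1-bromo-3-iodo-2,5-dimethoxybenzene F6. Borane 9 is then coupled with F6 (1.1 equiv) at rt, where oxidative addition into the C–I bond is much faster than into C–Br, and the route is rejoined at 10.

Step 8. The most likely failures are stalling of the hydrogenolysis after the fast quinone reduction and re-oxidation of the electron-rich hydroquinone by air during filtration and concentration. The first would come from the catalyst being covered by the polar triol, the second from the fact that the product is the most oxidizable compound of the route.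

Fallback: the two events are separated and no hydrogen is used. It sets out from 13. Aqueous Na2S2O4 in EtOAc reduces the quinone to 14, which is now isolated. BCl3 with pentamethylbenzene in CH2Cl2 at −78 °C then removes the benzyl group, and the route is rejoined at 15. This fallback makes no compound outside the compound list (F0).

## Further compounds

F1 | step 7 | 3-(benzyloxy)-5-[14-(3-bromo-2,5-dimethoxyphenyl)tetradecyl]phenol | COc1cc(Br)c(OC)c(CCCCCCCCCCCCCCc2cc(O)cc(OCc3ccccc3)c2)c1
F2 | step 7 | 21-membered macrocyclic diaryl ether, ring B as 1,4-dimethyl ether, ring A as benzyl ether | c1ccccc1COc1cc2cc(c1)Oc1cc(OC)cc(c1OC)CCCCCCCCCCCCCC2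
F3 | step 6 | 1,3-dibromo-5-methoxy-2-(methoxymethoxy)benzene | COCOc1c(Br)cc(OC)cc1Br
F4 | step 6 | {3-(benzyloxy)-5-[14-(3-bromo-5-methoxy-2-(methoxymethoxy)phenyl)tetradecyl]phenoxy}tri(propan-2-yl)silane | COCOc1c(Br)cc(OC)cc1CCCCCCCCCCCCCCc1cc(OCc2ccccc2)cc(O[Si](C(C)C)(C(C)C)C(C)C)c1
F5 | step 6 | 2-bromo-6-{14-[3-(benzyloxy)-5-(triisopropylsilyloxy)phenyl]tetradecyl}-4-methoxyphenol | COc1cc(Br)c(O)c(CCCCCCCCCCCCCCc2cc(OCc3ccccc3)cc(O[Si](C(C)C)(C(C)C)C(C)C)c2)c1
F6 | step 5 | 1-bromo-3-iodo-2,5-dimethoxybenzene | COc1cc(Br)c(OC)c(I)c1
F0 | step 8 | none | none
A1 | alternative 1 | 3-[3-allyl-2,5-dimethoxyphenoxy]-5-(tridec-12-en-1-yl)phenol | Oc1cc(CCCCCCCCCCCC=C)cc(Oc2cc(OC)cc(CC=C)c2OC)c1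
A2 | alternative 1 | 3-(tridec-12-en-1-yl)cyclobut-2-en-1-one | O=C1C=C(CCCCCCCCCCCC=C)C1
A3 | alternative 1 | 1-(ethynyloxy)-2,5-dimethoxy-3-(prop-2-en-1-yl)benzene | C#COc1cc(OC)cc(CC=C)c1OC
A4 | alternative 2 | 21-membered macrocyclic diaryl ether, ring B as 4-methoxyphenol, ring A as methyl ether | COc1cc2cc(c1)Oc1cc(OC)cc(c1O)CCCCCCCCCCCCCC2
A5 | alternative 2 | pentacarbonyl{(E)-1-methoxy-17-[3-(ethynyloxy)-5-methoxyphenyl]heptadec-2-en-1-ylidene}chromium | COC(/C=C/CCCCCCCCCCCCCCc1cc(OC)cc(OC#C)c1)=[Cr](=C=O)(=C=O)(=C=O)(=C=O)=C=O
A6 | alternative 3 | 21-membered cyclophane with free ring B phenol, two methyl ethers and an (E)-alkene in the chain | COc1cc2cc(c1)Oc1cc(OC)cc(c1O)C/C=C/CCCCCCCCCCC2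
A7 | alternative 3 | 19-membered macrocyclic aryl 1-alkylallyl ether (ring B phenol oxygen bonded to the vinyl-bearing chain carbon) | C=CC1CCCCCCCCCCCc2cc(OC)cc(c2)Oc2cc(OC)ccc2O1
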